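**Assumptions (one line each).** The configuration is taken literally from the SMILES: (1R,5S,6R,7R), with the 4‑hydroxyphenyl at C7 exo, the resorcinol ring at C6 endo, and the two aryls trans. The C2 carbinol and C4 ether centres of intermediates 13–15 are carried as epimer mixtures because both become sp² in step 11. TBS = tert‑butyldimethylsilyl, TMS = trimethylsilyl. The route is designed on paper and has not been run.

## Retrosynthetic overview

1. Target ⇐ tetra‑TBS ether ⇐ C2‑hydroxy/C4‑alkoxy bicyclo[3.2.1]octan‑8‑one, by oxidation and β‑elimination to unveil the enone.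
2. The six‑membered ring (C4–C5 bond) is closed last by an intramolecular Mukaiyama aldol: the C5 enol silane of a cyclopentanone attacks a ketal‑derived oxocarbenium at C4.
3. The cyclopentanone comes from a three‑component union: (S)‑4‑arylcyclopentenone + aryl cuprate + aldehyde carrying C2–C4 and the styryl unit.
4. The enone comes from (S)‑4‑silyloxycyclopentenone (its single stereocentre relays all others); the aldehyde comes from an HWE / ketalisation / DIBAL sequence.
5. Ring order: aryl rings are bought; the cyclopentanone (C1, C5–C8) is in place first; the cyclohexenone ring is formed last.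

## Route

**Step 1**
Reactants: **1** 5‑bromoresorcinol
Product: **2** 1‑bromo‑3,5‑bis(TBSO)benzene
Conditions: TBSCl, imidazole, DMF, rt
Reagents that add atoms: TBSCl, CC(C)(C)[Si](C)(C)Cl
Why: Standard phenol silylation; TBS survives Grignard, cuprate, LDA and Lewis acid steps and is removed by fluoride at the end.

**Step 2**
Reactants: **3** 4‑bromophenol
Product: **4** (4‑bromophenoxy)(tert‑butyl)dimethylsilane
Conditions: TBSCl, imidazole, DMF, rt
Reagents that add atoms: TBSCl, CC(C)(C)[Si](C)(C)Cl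
Why: Phenol silylation, as in step 1.

**Step 3**
Reactants: **5** 4‑(TBSO)benzaldehyde; **6** ethyl 4‑(diethoxyphosphoryl)‑3‑oxobutanoate
Product: **7** ethyl (E)‑5‑[4‑(TBSO)phenyl]‑3‑oxopent‑4‑enoate
Conditions: NaH (2.2 equiv), THF, 0 °C → rt; aq. NH4Cl
Reagents that add atoms: none beyond 5 and 6
Why: Horner–Wadsworth–Emmons olefination of the phosphonate dianion, which reacts only at the P‑bearing carbon and gives the E‑alkene.

**Step 4**
Reactants: **7**
Product: **8** ethyl 2‑{2‑[(E)‑2‑(4‑(TBSO)phenyl)ethenyl]‑1,3‑dioxolan‑2‑yl}acetate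
Conditions: TMSOCH2CH2OTMS, TMSOTf (cat.), CH2Cl2, −78 → −20 °C
Reagents that add atoms: 1,2‑bis(trimethylsilyloxy)ethane, C[Si](C)(C)OCCO[Si](C)(C)C
Why: Noyori ketalisation under kinetic, non‑aqueous conditions protects the enone carbonyl without alkene migration; the dioxolane later serves as the latent C4 electrophile.

**Step 5**
Reactants: **8**
Product: **9** 2‑{2‑[(E)‑2‑(4‑(TBSO)phenyl)ethenyl]‑1,3‑dioxolan‑2‑yl}acetaldehyde
Conditions: DIBAL‑H (1.05 equiv), CH2Cl2, −78 °C; Rochelle salt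
Reagents that add atoms: none
Why: DIBAL half‑reduction of the ester; the ketal oxygen chelates and stabilises the tetrahedral intermediate so the aldehyde is released only on work‑up.

**Step 6**
Reactants: **10** (S)‑4‑(TBSO)cyclopent‑2‑en‑1‑one; **2**
Product: **11** (3R,4S)‑3‑[3,5‑bis(TBSO)phenyl]‑4‑(TBSO)cyclopentan‑1‑one (trans)
Conditions: 2, Mg, THF (Grignard); CuBr·SMe2 (20 mol %), TMSCl, THF, −78 °C, then 10; dilute HCl work‑up
Reagents that add atoms: none beyond 2 (TMSCl, C[Si](C)(C)Cl, is a transient enolate trap lost on work‑up)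
Why: Cu‑catalysed conjugate addition of the aryl Grignard anti to the C4 silyloxy group; this sets the resorcinol‑bearing carbon (future C6) from the chiral‑pool centre.

**Step 7**
Reactants: **11**
Product: **12** (S)‑4‑[3,5‑bis(TBSO)phenyl]cyclopent‑2‑en‑1‑one
Conditions: DBU (1.2 equiv), CH2Cl2, 0 °C, short reaction time
Reagents that add atoms: none
Why: E1cB β‑elimination of silanol from the β‑silyloxy ketone; the aryl‑bearing stereocentre is not involved and is retained.

**Step 8**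
Reactants: **12**; **4**; **9**
Product: **13** (2R,3R,4S)‑4‑[3,5‑bis(TBSO)phenyl]‑3‑[4‑(TBSO)phenyl]‑2‑{1‑hydroxy‑2‑[2‑((E)‑4‑(TBSO)styryl)‑1,3‑dioxolan‑2‑yl]ethyl}cyclopentan‑1‑one (carbinol epimers)
Conditions: 4, Mg, THF (Grignard, 1.2 equiv); CuBr·SMe2 (10 mol %), THF, −78 °C, add 12; then 9 (1.5 equiv), −78 °C; aq. NH4Cl
Reagents that add atoms: none beyond 4 and 9
Why: Tandem conjugate addition–aldol (three‑component coupling). The aryl adds anti to the C4 aryl, giving the trans‑diaryl unit, and the regiospecific enolate captures the aldehyde anti to the new aryl, setting the future C1 and C7.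

**Step 9**
Reactants: **13**
Product: **14** (3R,4R,5R)‑1‑(trimethylsilyloxy)cyclopent‑1‑ene bearing 3‑[3,5‑bis(TBSO)phenyl], 4‑[4‑(TBSO)phenyl] and the 5‑side chain as its O‑TMS ether
Conditions: TMSCl (4 equiv), then LDA (2.5 equiv), THF, −78 → −40 °C (in situ quench); cold pentane/NaHCO3 work‑up, used crude
Reagents that add atoms: TMSCl, C[Si](C)(C)Cl
Why: Kinetic deprotonation takes the unhindered C5 methylene rather than the tertiary C2–H, and in situ silylation gives the less substituted enol silane and caps the carbinol; the ketal and aryl silyl ethers are inert to LDA.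

**Step 10 (key ring closure)**
Reactants: **14**
Product: **15** (1R,5S,6R,7R)‑6‑[3,5‑bis(TBSO)phenyl]‑2‑hydroxy‑4‑(2‑hydroxyethoxy)‑7‑[4‑(TBSO)phenyl]‑4‑[(E)‑4‑(TBSO)styryl]bicyclo[3.2.1]octan‑8‑one (C2/C4 epimers)
Conditions: TMSOTf (1.2 equiv), 2,6‑di‑tert‑butyl‑4‑methylpyridine, CH2Cl2 (0.01 M), −78 → −40 °C; then citric acid, MeOH, 0 °C (cleaves the O‑TMS ethers)
Reagents that add atoms: none
Why: Intramolecular Mukaiyama aldol (ketal variant). TMSOTf opens the dioxolane to an oxocarbenium at C4 and the C5 enol silane attacks it in a 6‑ring closure. The tether forces the new bond onto the face of the C1 side chain, which fixes C5 and places the resorcinol aryl endo and the 4‑oxyphenyl exo.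

**Step 11**
Reactants: **15**
Product: **16** (1R,5S,6R,7R)‑6‑[3,5‑bis(TBSO)phenyl]‑7‑[4‑(TBSO)phenyl]‑4‑[(E)‑4‑(TBSO)styryl]bicyclo[3.2.1]oct‑3‑ene‑2,8‑dione
Conditions: Dess–Martin periodinane (3 equiv), NaHCO3, CH2Cl2, 0 °C → rt; then DBU (2 equiv), 0 °C
Reagents that add atoms: none
Why: Dess–Martin oxidation gives the C2 ketone (and oxidises the hydroxyethyl terminus), then E1cB loss of the tertiary C4 alkoxide gives the conjugated dienone. Only C3 can enolise because C1 and C5 are bridgeheads, so the four stereocentres are untouched.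

**Step 12**
Reactants: **16**
Product: **17** (1R,5S,6R,7R)‑6‑(3,5‑dihydroxyphenyl)‑7‑(4‑hydroxyphenyl)‑4‑[(E)‑2‑(4‑hydroxyphenyl)ethenyl]bicyclo[3.2.1]oct‑3‑ene‑2,8‑dione
Conditions: TBAF (5 equiv), AcOH (5 equiv), THF, 0 °C; reverse‑phase purification
Reagents that add atoms: none
Why: Fluoride desilylation of the four aryl silyl ethers; acetic acid buffering avoids phenoxide or hydroxide attack (retro‑Claisen) on the non‑enolisable 1,3‑diketone.

## Compound list

1 | 5‑bromoresorcinol | Oc1cc(O)cc(Br)c1 | starting material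
2 | 1‑bromo‑3,5‑bis(TBSO)benzene | Brc1cc(O[Si](C)(C)C(C)(C)C)cc(O[Si](C)(C)C(C)(C)C)c1 | intermediate
3 | 4‑bromophenol | Oc1ccc(Br)cc1 | starting material
4 | (4‑bromophenoxy)(tert‑butyl)dimethylsilane | Brc1ccc(O[Si](C)(C)C(C)(C)C)cc1 | intermediate
5 | 4‑(TBSO)benzaldehyde | O=Cc1ccc(O[Si](C)(C)C(C)(C)C)cc1 | starting material
6 | ethyl 4‑(diethoxyphosphoryl)‑3‑oxobutanoate | CCOC(=O)CC(=O)CP(=O)(OCC)OCC | starting material
7 | ethyl (E)‑5‑[4‑(TBSO)phenyl]‑3‑oxopent‑4‑enoate | CCOC(=O)CC(=O)/C=C/c1ccc(O[Si](C)(C)C(C)(C)C)cc1 | intermediate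
8 | dioxolane ester | CCOC(=O)CC1(/C=C/c2ccc(O[Si](C)(C)C(C)(C)C)cc2)OCCO1 | intermediate
9 | dioxolane aldehyde | O=CCC1(/C=C/c2ccc(O[Si](C)(C)C(C)(C)C)cc2)OCCO1 | intermediate
10 | (S)‑4‑(TBSO)cyclopent‑2‑en‑1‑one | O=C1C=C[C@@H](O[Si](C)(C)C(C)(C)C)C1 | starting material
11 | (3R,4S)‑3‑aryl‑4‑(TBSO)cyclopentanone | O=C1C[C@H](c2cc(O[Si](C)(C)C(C)(C)C)cc(O[Si](C)(C)C(C)(C)C)c2)[C@@H](O[Si](C)(C)C(C)(C)C)C1 | intermediate
12 | (S)‑4‑[3,5‑bis(TBSO)phenyl]cyclopent‑2‑en‑1‑one | O=C1C=C[C@@H](c2cc(O[Si](C)(C)C(C)(C)C)cc(O[Si](C)(C)C(C)(C)C)c2)C1 | intermediate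
13 | (2R,3R,4S) aldol adduct | O=C1[C@@H](C(O)CC2(/C=C/c3ccc(O[Si](C)(C)C(C)(C)C)cc3)OCCO2)[C@H](c2ccc(O[Si](C)(C)C(C)(C)C)cc2)[C@@H](c2cc(O[Si](C)(C)C(C)(C)C)cc(O[Si](C)(C)C(C)(C)C)c2)C1 | intermediate
14 | (3R,4R,5R) bis‑TMS enol silane | C[Si](C)(C)OC1=C[C@H](c2cc(O[Si](C)(C)C(C)(C)C)cc(O[Si](C)(C)C(C)(C)C)c2)[C@@H](c2ccc(O[Si](C)(C)C(C)(C)C)cc2)[C@@H]1C(O[Si](C)(C)C)CC1(/C=C/c2ccc(O[Si](C)(C)C(C)(C)C)cc2)OCCO1 | intermediate
15 | bicyclic keto diol | OC1CC(OCCO)(/C=C/c3ccc(O[Si](C)(C)C(C)(C)C)cc3)[C@H]2C(=O)[C@@H]1[C@H](c1ccc(O[Si](C)(C)C(C)(C)C)cc1)[C@H]2c1cc(O[Si](C)(C)C(C)(C)C)cc(O[Si](C)(C)C(C)(C)C)c1 | intermediate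
16 | tetra‑TBS derivative of the target | O=C1C=C(/C=C/c3ccc(O[Si](C)(C)C(C)(C)C)cc3)[C@H]2C(=O)[C@@H]1[C@H](c1ccc(O[Si](C)(C)C(C)(C)C)cc1)[C@H]2c1cc(O[Si](C)(C)C(C)(C)C)cc(O[Si](C)(C)C(C)(C)C)c1 | intermediate
17 | (1R,5S,6R,7R)‑6‑(3,5‑dihydroxyphenyl)‑7‑(4‑hydroxyphenyl)‑4‑[(E)‑2‑(4‑hydroxyphenyl)ethenyl]bicyclo[3.2.1]oct‑3‑ene‑2,8‑dione | O=C1C=C(/C=C/c2ccc(O)cc2)[C@H]2C(=O)[C@@H]1[C@H](c1ccc(O)cc1)[C@H]2c1cc(O)cc(O)c1 | target

## Summary

**Total steps:** 12.

**Longest linear sequence:** 8 (steps 1 → 6 → 7 → 8 → 9 → 10 → 11 → 12; the aldehyde branch 3 → 4 → 5 → 8 → … → 12 is also 8).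

**Three steps most likely to fail, with fallbacks:**

- **Step 10 (bridging Mukaiyama aldol).** The oxocarbenium is stabilised and hindered, and the new bond forms syn to the C6 aryl. Fallback: use 3‑(triethylsilyloxy)propanal in step 8 in place of 9, close the ring by aldol onto a C4 aldehyde, oxidise to the C4 ketone, form the enol triflate (only C3 can enolise), and attach the 4‑silyloxystyryl unit by Heck or Suzuki coupling. The C2 oxygen would be carried as a silyl ether and oxidised before the coupling.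
- **Step 7 (DBU elimination).** The γ‑aryl enone 12 can racemise through its dienolate or isomerise to the 3‑arylcyclopentenone. Fallback: make 12 without base by enantioselective Heck–Matsuda desymmetrisation of cyclopent‑3‑en‑1‑ol with the 3,5‑dioxygenated arenediazonium salt, followed by MnO2 oxidation of the allylic alcohol.
- **Step 4 (ketalisation).** Keto ester 7 is largely enolised and conjugated, so ketalisation may be slow or give glycol conjugate addition. Fallback: form the ketal before the aryl is present, i.e. Heck coupling of bromide 4 (or its iodide) with ethyl 2‑(2‑vinyl‑1,3‑dioxolan‑2‑yl)acetate to give 8 directly.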